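**Retrosynthetic overview**

1. Numbering (chroman): O1, C2 (CMe2), C3 (CHOH), C4 (CH2), C4a, C5 (OH), C6 (acyl), C7 (OMe), C8 (H), C8a; ring A = benzene ring, ring B = dihydropyran ring, ring C = 4-hydroxyphenyl ring.
2. Enone C=C (Claisen–Schmidt) ⇒ 6-acetylchroman-3-ol + O-protected 4-hydroxybenzaldehyde; C3 carbinol ⇒ C3 ketone (enantioselective reduction).
3. Key disconnection C4–C4a of ring B ⇒ aryl 1,1-dimethylpropargyl ether: oxidation of the terminal alkyne gives an α-oxo gold carbene whose carbene carbon (C4) is attacked by C4a, so ring closure and C3 oxygenation occur in one operation.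
4. Enabling feature: the C3 oxygen sits on the carbon between quaternary C2 and C4, which is the internal alkyne carbon of a propargyl ether on O1. C4a is the ring A carbon between O1 and the C5 hydroxyl, which is tied to the C6 carbonyl in a six-membered hydrogen-bonded chelate; this leaves C4a open while the C7 methoxy group shields C8.
5. O1–C2 ⇒ 1-(2,4-dihydroxy-6-methoxyphenyl)ethanone + 3-chloro-3-methylbut-1-yne; ring order: ring A bought, ring B closed in step 2, ring C (bought) attached in step 4.

Key step: step 2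

Remark: 1-(2,4-dihydroxy-6-methoxyphenyl)ethanone and 4-(methoxymethoxy)benzaldehyde are taken as catalogue compounds, and the hydrogen-bonded C5 hydroxyl is assumed to need no protection before the condensation.

**Step 1**
Reactants: 1 1-(2,4-dihydroxy-6-methoxyphenyl)ethan-1-one; 2 3-chloro-3-methylbut-1-yne
Product: 3 1-{2-hydroxy-6-methoxy-4-[(2-methylbut-3-yn-2-yl)oxy]phenyl}ethan-1-one
Conditions: 2 (1.5 equiv), CuCl2·2H2O (1 mol %), DBU (1.3 equiv), MeCN, 0 °C
Reagents that add atoms: 3-chloro-3-methylbut-1-yne (compound 2), CC(C)(Cl)C#C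
Why: Copper-catalysed propargylic substitution of the tertiary chloride by the phenoxide should alkylate only the free, more acidic 4-OH, because the 2-OH is locked in the hydrogen bond to the acetyl carbonyl.

**Step 2**
Reactants: 3 1-{2-hydroxy-6-methoxy-4-[(2-methylbut-3-yn-2-yl)oxy]phenyl}ethan-1-one
Product: 5 6-acetyl-5-hydroxy-7-methoxy-2,2-dimethyl-2H-chromen-3(4H)-one, via α-oxo gold carbene 4 (not isolated)
Conditions: [(Me4tBuXPhos)Au]NTf2 (5 mol %; Me4tBuXPhos = di-tert-butyl(2',4',6'-triisopropyl-3,4,5,6-tetramethylbiphenyl-2-yl)phosphine), 2,6-dichloropyridine N-oxide (1.5 equiv), ClCH2CH2Cl, rt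
Reagents that add atoms: 2,6-dichloropyridine N-oxide, [O-][n+]1c(Cl)cccc1Cl
Why: The cationic monovalent gold centre activates the terminal alkyne of 3, the N-oxide oxygen adds to the internal alkyne carbon (future C3) and N–O cleavage releases 2,6-dichloropyridine to leave the α-oxo gold carbene 4, whose electrophilic carbene carbon (future C4) is attacked by C4a of ring A; rearomatisation and protodeauration give 5. The closest known reaction type is the gold-catalysed N-oxide oxidation of aryl propargyl ethers to chroman-3-ones with bulky biaryl phosphine ligands, the diazo-free counterpart of the Rh2(OAc)4-catalysed cyclisation of aryloxymethyl diazoketones. Ring B is closed in a six-membered mode by Friedel–Crafts-type carbene insertion into the C4a–H bond, C4–C4a being the only new ring bond since O1–C2 and C2–C3 are already in the tether, and the gem-dimethyl group at C2 favours the folded conformer and excludes any 1,2-hydrogen shift. No stereocentre is formed: C3 is delivered as a ketone that cannot enolise toward C2, ready for reagent control in step 3. The step needs site selectivity for C4a over C8 and oxygen transfer ahead of direct hydroarylation of the alkyne. The first should follow from the hydrogen-bonded C5–OH···O=C chelate, which keeps the C5 oxygen small and raises the double-bond character of C4a–C8a, while the methyl of the C7 methoxy group is turned toward C8 by the acetyl group; the second from the bulky ligand, the excess of N-oxide and the damping of ring A by the para acetyl group.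

**Step 3**
Reactants: 5 6-acetyl-5-hydroxy-7-methoxy-2,2-dimethyl-2H-chromen-3(4H)-one
Product: 6 1-[(3R)-3,5-dihydroxy-7-methoxy-2,2-dimethyl-3,4-dihydro-2H-chromen-6-yl]ethan-1-one
Conditions: (S)-2-methyl-CBS-oxazaborolidine (20 mol %), catecholborane (2.2 equiv), toluene, −78 °C; then MeOH, aq NaHCO3
Reagents that add atoms: none
Why: Corey–Bakshi–Shibata reduction, in which the ketone binds the oxazaborolidine boron on the side of the small C4 methylene flank and away from the quaternary C2, so hydride should add to the face that gives the (3R)-alcohol (same sense as tert-butyl methyl ketone with the (S)-catalyst), while the chelated, doubly ortho-substituted aryl ketone is too hindered and too weakly basic to be activated at −78 °C.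

**Step 4**
Reactants: 6 1-[(3R)-3,5-dihydroxy-7-methoxy-2,2-dimethyl-3,4-dihydro-2H-chromen-6-yl]ethan-1-one; 7 4-(methoxymethoxy)benzaldehyde
Product: 9 (2E)-1-[(3R)-3,5-dihydroxy-7-methoxy-2,2-dimethyl-3,4-dihydro-2H-chromen-6-yl]-3-[4-(methoxymethoxy)phenyl]prop-2-en-1-one, via aldol adduct 8 (not isolated)
Conditions: KOH (50% aq), EtOH, 0 °C to rt; then AcOH to pH 6
Reagents that add atoms: 4-(methoxymethoxy)benzaldehyde (compound 7), COCOc1ccc(C=O)cc1
Why: Claisen–Schmidt condensation, in which the methyl ketone enolate adds to the non-enolisable aldehyde and aldol 8 loses water by E1cB to the thermodynamically preferred E-enone; the C3 stereocentre has no acidic neighbour and should be untouched.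

**Step 5**
Reactants: 9 (2E)-1-[(3R)-3,5-dihydroxy-7-methoxy-2,2-dimethyl-3,4-dihydro-2H-chromen-6-yl]-3-[4-(methoxymethoxy)phenyl]prop-2-en-1-one
Product: 10 (2E)-1-[(3R)-3,5-dihydroxy-7-methoxy-2,2-dimethyl-3,4-dihydro-2H-chromen-6-yl]-3-(4-hydroxyphenyl)prop-2-en-1-one
Conditions: HCl (3 M aq), MeOH, rt
Reagents that add atoms: none
Why: Acid-catalysed transacetalisation of the phenolic methoxymethyl ether to methanol should free the 4-hydroxyl, while the methyl ether, the tertiary ring ether, the secondary alcohol and the E-enone are expected to tolerate dilute acid at room temperature.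

**Compound list**

1 | 1-(2,4-dihydroxy-6-methoxyphenyl)ethan-1-one | COc1cc(O)cc(O)c1C(C)=O | starting material
2 | 3-chloro-3-methylbut-1-yne | CC(C)(Cl)C#C | starting material
3 | 1-{2-hydroxy-6-methoxy-4-[(2-methylbut-3-yn-2-yl)oxy]phenyl}ethan-1-one | COc1cc(OC(C)(C)C#C)cc(O)c1C(C)=O | intermediate
4 | α-oxo gold carbene [(Me4tBuXPhos)Au=CH–C(=O)–C(CH3)2–OAr]NTf2, Ar = 4-acetyl-3-hydroxy-5-methoxyphenyl (not isolated) | COc1cc(OC(C)(C)C(=O)C=[Au][P+](C(C)(C)C)(C(C)(C)C)c2c(C)c(C)c(C)c(C)c2-c2c(C(C)C)cc(C(C)C)cc2C(C)C)cc(O)c1C(C)=O.[N-](S(=O)(=O)C(F)(F)F)S(=O)(=O)C(F)(F)F | intermediate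
5 | 6-acetyl-5-hydroxy-7-methoxy-2,2-dimethyl-2H-chromen-3(4H)-one | COc1cc2OC(C)(C)C(=O)Cc2c(O)c1C(C)=O | intermediate
6 | 1-[(3R)-3,5-dihydroxy-7-methoxy-2,2-dimethyl-3,4-dihydro-2H-chromen-6-yl]ethan-1-one | COc1cc2c(c(O)c1C(C)=O)C[C@@H](O)C(C)(C)O2 | intermediate
7 | 4-(methoxymethoxy)benzaldehyde | COCOc1ccc(C=O)cc1 | starting material
8 | aldol adduct 3-hydroxy-1-[(3R)-3,5-dihydroxy-7-methoxy-2,2-dimethyl-3,4-dihydro-2H-chromen-6-yl]-3-[4-(methoxymethoxy)phenyl]propan-1-one, both epimers at the new carbinol (not isolated) | COc1cc2c(c(O)c1C(=O)CC(O)c1ccc(OCOC)cc1)C[C@@H](O)C(C)(C)O2 | intermediate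
9 | (2E)-1-[(3R)-3,5-dihydroxy-7-methoxy-2,2-dimethyl-3,4-dihydro-2H-chromen-6-yl]-3-[4-(methoxymethoxy)phenyl]prop-2-en-1-one | COc1cc2c(c(O)c1C(=O)/C=C/c1ccc(OCOC)cc1)C[C@@H](O)C(C)(C)O2 | intermediate
10 | (2E)-1-[(3R)-3,5-dihydroxy-7-methoxy-2,2-dimethyl-3,4-dihydro-2H-chromen-6-yl]-3-(4-hydroxyphenyl)prop-2-en-1-one | COc1cc2c(c(O)c1C(=O)/C=C/c1ccc(O)cc1)C[C@@H](O)C(C)(C)O2 | target

**Totals**

Total step count: 5. Longest linear sequence: 5 steps (1 → 3 → 5 → 6 → 9 → 10).

**Steps most likely to fail**

Step 2. The ring may attack the gold-activated alkyne before oxygen transfer (direct hydroarylation to the chromene), the carbene may be attacked at C8 instead of C4a, or the carbene may take up a second oxygen. The fallback sets out from 3 and comes back at 6, so that ketone 5 and step 3 are bypassed. Heating 3 in N,N-diethylaniline at 180 °C should trigger the aromatic propargyl Claisen rearrangement, 1,5-hydrogen shift and oxa-6π electrocyclisation, whose site selectivity is governed by the chelate-fixed C4a–C8a double bond, to give the chromene 1-(5-hydroxy-7-methoxy-2,2-dimethyl-2H-chromen-6-yl)ethan-1-one F1. Jacobsen–Katsuki epoxidation with (R,R)-N,N'-bis(3,5-di-tert-butylsalicylidene)cyclohexane-1,2-diaminomanganese chloride [(salen)MnCl], mCPBA and N-methylmorpholine N-oxide in CH2Cl2 at −78 °C should then give 1-[(3R,4R)-3,4-epoxy-5-hydroxy-7-methoxy-2,2-dimethyl-3,4-dihydro-2H-chromen-6-yl]ethan-1-one F2. Hydrogenolysis of its benzylic C4–O bond (H2, Pd/C, EtOAc) leaves the C3 centre untouched and should give 6.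

Step 3. Hydride may be delivered to the chelated C6 acetyl group through an aryloxyborane formed at the C5 hydroxyl, or facial discrimination may be poor because both flanks of the ketone are ring carbons. The fallback sets out from 5 and comes back at 6 by resolution instead of asymmetric induction. NaBH4 in MeOH at 0 °C, where the aryl ketone is shielded as its phenoxide, should give racemic 1-(3,5-dihydroxy-7-methoxy-2,2-dimethyl-3,4-dihydro-2H-chromen-6-yl)ethan-1-one F3. Acylation with Burkholderia cepacia lipase and vinyl acetate in tBuOMe at 40 °C is expected, by the usual empirical preference of lipases for secondary alcohols, to convert the (3R)-enantiomer into (3R)-6-acetyl-5-hydroxy-7-methoxy-2,2-dimethyl-3,4-dihydro-2H-chromen-3-yl acetate F4 and to leave 1-[(3S)-3,5-dihydroxy-7-methoxy-2,2-dimethyl-3,4-dihydro-2H-chromen-6-yl]ethan-1-one F5. After separation, methanolysis of F4 (K2CO3, MeOH) gives 6, and F5 can be returned to 5 by oxidation with Dess–Martin periodinane.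

Step 5. During acetal cleavage the acid may promote intramolecular oxa-Michael addition of the C5 hydroxyl to the enone (chalcone-to-flavanone isomerisation). The fallback sets out from 6 and comes back at 10 without any protecting group. Compound 6 is condensed directly with commercial 4-hydroxybenzaldehyde (KOH, EtOH/H2O, rt, prolonged reaction time) through the aldol adduct 3-hydroxy-1-[(3R)-3,5-dihydroxy-7-methoxy-2,2-dimethyl-3,4-dihydro-2H-chromen-6-yl]-3-(4-hydroxyphenyl)propan-1-one F6, and the mixture is neutralised cold with AcOH, so that the enone never meets strong acid.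

**Further compounds**

F1 | step 2 | 1-(5-hydroxy-7-methoxy-2,2-dimethyl-2H-chromen-6-yl)ethan-1-one | COc1cc2OC(C)(C)C=Cc2c(O)c1C(C)=O
F2 | step 2 | 1-[(3R,4R)-3,4-epoxy-5-hydroxy-7-methoxy-2,2-dimethyl-3,4-dihydro-2H-chromen-6-yl]ethan-1-one | COc1cc2OC(C)(C)[C@@H]3O[C@@H]3c2c(O)c1C(C)=O
F3 | step 3 | racemic 1-(3,5-dihydroxy-7-methoxy-2,2-dimethyl-3,4-dihydro-2H-chromen-6-yl)ethan-1-one | COc1cc2c(c(O)c1C(C)=O)CC(O)C(C)(C)O2
F4 | step 3 | (3R)-6-acetyl-5-hydroxy-7-methoxy-2,2-dimethyl-3,4-dihydro-2H-chromen-3-yl acetate | COc1cc2c(c(O)c1C(C)=O)C[C@@H](OC(C)=O)C(C)(C)O2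
F5 | step 3 | 1-[(3S)-3,5-dihydroxy-7-methoxy-2,2-dimethyl-3,4-dihydro-2H-chromen-6-yl]ethan-1-one | COc1cc2c(c(O)c1C(C)=O)C[C@H](O)C(C)(C)O2
F6 | step 5 | 3-hydroxy-1-[(3R)-3,5-dihydroxy-7-methoxy-2,2-dimethyl-3,4-dihydro-2H-chromen-6-yl]-3-(4-hydroxyphenyl)propan-1-one (both epimers at the new carbinol) | COc1cc2c(c(O)c1C(=O)CC(O)c1ccc(O)cc1)C[C@@H](O)C(C)(C)O2
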